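**Retrosynthetic overview**

1. Caraganin C is an all-trans 2,3,4-trisubstituted 7-methoxychroman; the two phenols are freed last, and the E-styryl arm comes from cross-metathesis of a C4 vinyl group.
2. Key disconnection: the aryl ether bond O1–C8a. The pyran ring closes when the C2 alkoxide adds to a ring-A aryne (triple bond C8–C8a) generated from a C8a bromide and a C8 triflate, both inherited from 2-bromoisovanillin and both lost in the same operation.
3. Enabling feature: C8 of ring A bears only H and lies between the C7 methoxy group and C8a, so the C8–C8a aryne is a 3-methoxyaryne that takes nucleophiles at C8a; the C2 oxygen, tied to C4a through C4–C3, can reach only C8a (six-membered closure).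
4. C2 is set by Felkin–Anh reduction of the aryl ketone (aldehyde plus aryl Grignard, then oxidation); C3 and C4 are set together by iridium/enamine dual-catalytic α-allylation of a 3-arylpropanal with a racemic aryl vinyl carbinol.
5. Ring order: the four benzene rings are bought; the pyran ring is the only ring formed (step 9).

Key step: step 9

Assumption: in step 5 the sense of induction is assigned by analogy (the (S)-amine for the 2R centre, the (S)-ligand for the 3R centre); the two catalysts act independently, so the other ligand enantiomer is used if its sense proves opposite.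

Abbreviations in names: TBS = tert-butyldimethylsilyl, Tf = trifluoromethanesulfonyl.

**Route**

Step 1
Reactants: 1 2-bromo-3-hydroxy-4-methoxybenzaldehyde (2-bromoisovanillin)
Product: 2 2-bromo-3-formyl-6-methoxyphenyl trifluoromethanesulfonate
Conditions: Tf2O, pyridine, CH2Cl2, 0 °C
Reagents that add atoms: trifluoromethanesulfonic anhydride, O=S(=O)(OS(=O)(=O)C(F)(F)F)C(F)(F)F
Why: O-sulfonylation of the phenol places the leaving group on the future C8 next to the C8a bromide, and no stereocenter is involved.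

Step 2
Reactants: 2 2-bromo-3-formyl-6-methoxyphenyl trifluoromethanesulfonate
Product: 3 rac-2-bromo-3-(1-hydroxyprop-2-en-1-yl)-6-methoxyphenyl trifluoromethanesulfonate
Conditions: CH2=CHMgBr, THF, −78 °C; aqueous work-up
Reagents that add atoms: vinylmagnesium bromide, C=C[Mg]Br
Why: Grignard 1,2-addition to the aldehyde should outrun attack on the aryl triflate at −78 °C, and the racemate suffices because step 5 is enantioconvergent.

Step 3
Reactants: 4 methyl 3-(4-hydroxyphenyl)propanoate
Product: 5 methyl 3-[4-(tert-butyldimethylsilyloxy)phenyl]propanoate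
Conditions: TBSCl, imidazole, DMF, 23 °C
Reagents that add atoms: tert-butyldimethylsilyl chloride, CC(C)(C)[Si](C)(C)Cl
Why: Silylation of the phenol masks it against the organometallic and oxidation steps and allows a fluoride release at the end.

Step 4
Reactants: 5 methyl 3-[4-(tert-butyldimethylsilyloxy)phenyl]propanoate
Product: 6 3-[4-(tert-butyldimethylsilyloxy)phenyl]propanal
Conditions: i-Bu2AlH (1.05 equiv), CH2Cl2, −78 °C; aqueous KNaC4H4O6 (sodium potassium tartrate)
Reagents that add atoms: none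
Why: Partial reduction of the ester with a dialkylaluminium hydride should stop at the aldehyde oxidation level at −78 °C.

Step 5
Reactants: 3 rac-2-bromo-3-(1-hydroxyprop-2-en-1-yl)-6-methoxyphenyl trifluoromethanesulfonate and 6 3-[4-(tert-butyldimethylsilyloxy)phenyl]propanal (2.5 equiv)
Product: 7 (2R,3R)-3-[2-bromo-4-methoxy-3-(TfO)phenyl]-2-[4-(TBSO)benzyl]pent-4-enal
Conditions: [Ir(cod)Cl]2 (3 mol%), (S)-BINOL-derived N-(5H-dibenzo[b,f]azepin-5-yl) phosphoramidite (P,olefin ligand, 12 mol%), (S)-α,α-bis[3,5-bis(trifluoromethyl)phenyl]prolinol trimethylsilyl ether (15 mol%), (MeO)2P(O)OH (50 mol%), ClCH2CH2Cl, 25 °C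
Reagents that add atoms: none
Why: In this stereodivergent dual catalysis (iridium-catalysed allylic substitution merged with enamine catalysis) the racemic carbinol should ionise with loss of water to one chiral allyliridium electrophile whose ligand sets the allylic centre (3R) at the branched terminus, while the chiral amine activates 6 as an enamine with one open face and sets the α-centre (2R), giving the anti isomer.

Step 6
Reactants: 7 (2R,3R)-3-[2-bromo-4-methoxy-3-(TfO)phenyl]-2-[4-(TBSO)benzyl]pent-4-enal and 8 2,4-dimethoxyphenylmagnesium bromide (THF solution)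
Product: 9 (2R,3R)-3-[2-bromo-4-methoxy-3-(TfO)phenyl]-2-[4-(TBSO)benzyl]-1-(2,4-dimethoxyphenyl)pent-4-en-1-ol (both C1 epimers)
Conditions: THF, −78 °C; aqueous work-up
Reagents that add atoms: none
Why: Aryl Grignard 1,2-addition at −78 °C should be faster than enolisation of the α-branched aldehyde, and the new carbinol centre need not be controlled because step 7 erases it.

Step 7
Reactants: 9 (2R,3R)-3-[2-bromo-4-methoxy-3-(TfO)phenyl]-2-[4-(TBSO)benzyl]-1-(2,4-dimethoxyphenyl)pent-4-en-1-ol (both C1 epimers)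
Product: 10 (2R,3R)-3-[2-bromo-4-methoxy-3-(TfO)phenyl]-2-[4-(TBSO)benzyl]-1-(2,4-dimethoxyphenyl)pent-4-en-1-one
Conditions: Dess–Martin periodinane, CH2Cl2, 0 to 23 °C
Reagents that add atoms: none
Why: Dess–Martin oxidation under near-neutral conditions should converge both epimers on one ketone without epimerising the α-centre.

Step 8
Reactants: 10 (2R,3R)-3-[2-bromo-4-methoxy-3-(TfO)phenyl]-2-[4-(TBSO)benzyl]-1-(2,4-dimethoxyphenyl)pent-4-en-1-one
Product: 11 (1R,2R,3R)-3-[2-bromo-4-methoxy-3-(TfO)phenyl]-2-[4-(TBSO)benzyl]-1-(2,4-dimethoxyphenyl)pent-4-en-1-ol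
Conditions: LiBH(s-Bu)3, THF, −78 °C; aqueous work-up
Reagents that add atoms: none
Why: In this Felkin–Anh-controlled ketone reduction the bulky hydride should enter anti to the branched CH(aryl)(vinyl) arm with the benzyl group beside the carbonyl oxygen, which sets 1R (hydroxyl anti to the benzyl arm in the zigzag chain).

Step 9
Reactants: 11 (1R,2R,3R)-3-[2-bromo-4-methoxy-3-(TfO)phenyl]-2-[4-(TBSO)benzyl]-1-(2,4-dimethoxyphenyl)pent-4-en-1-ol
Product: 14 (2R,3R,4R)-3-[4-(TBSO)benzyl]-2-(2,4-dimethoxyphenyl)-4-ethenyl-7-methoxychroman, via lithium alkoxide aryne 12 (not isolated), via 8-lithiochroman 13 (not isolated)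
Conditions: n-BuLi (2.1 equiv, slow addition), THF (0.02 M), −78 °C; H2O quench at −78 °C
Reagents that add atoms: none
Why: The first equivalent of n-BuLi makes the lithium alkoxide and the second exchanges the C8a bromide, whereupon loss of LiOTf from C8 gives aryne 12 (triple bond C8–C8a); the alkoxide oxygen adds to C8a and the resulting C8 aryllithium 13 is protonated on quench, so that bromide and triflate both leave without trace. The closest known reaction types are aryne generation from ortho-haloaryl triflates by halogen–lithium exchange and the intramolecular addition of alkoxides to arynes that gives chromans and dihydrobenzofurans. The pyran ring closes in the 6-exo-dig mode. No stereocenter is formed, and C2, C3 and C4 are retained because no bond to them is broken and all organolithium species live only at −78 °C, where the benzylic and allylic C4–H should not be removed. The step needs regioselectivity for C8a over C8 and capture by oxygen within the molecule: the C7 methoxy group beside the triple bond polarises the aryne so that the nucleophile enters at the distal carbon C8a and the charge develops at C8, and the C4–C3–C2 bridge from C4a permits only the six-membered closure. Slow addition of n-BuLi to a dilute solution keeps free butyllithium and a second substrate molecule away from the aryne.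

Step 10
Reactants: 14 (2R,3R,4R)-3-[4-(TBSO)benzyl]-2-(2,4-dimethoxyphenyl)-4-ethenyl-7-methoxychroman and 15 4-(tert-butyldimethylsilyloxy)styrene (3 equiv)
Product: 16 (2R,3R,4R)-3-[4-(TBSO)benzyl]-2-(2,4-dimethoxyphenyl)-7-methoxy-4-[(E)-2-(4-(TBSO)phenyl)ethenyl]chroman
Conditions: second-generation Grubbs catalyst (5 mol%), 1,4-benzoquinone (10 mol%), CH2Cl2, 40 °C
Reagents that add atoms: none
Why: Olefin cross-metathesis between the hindered, slowly dimerising C4 vinyl group and an excess of the styrene should give the E-styryl alkene under thermodynamic control with loss of ethene, the quinone suppressing double-bond migration.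

Step 11
Reactants: 16 (2R,3R,4R)-3-[4-(TBSO)benzyl]-2-(2,4-dimethoxyphenyl)-7-methoxy-4-[(E)-2-(4-(TBSO)phenyl)ethenyl]chroman
Product: 17 caraganin C, (2R,3R,4R)-2-(2,4-dimethoxyphenyl)-3-(4-hydroxybenzyl)-4-[(E)-2-(4-hydroxyphenyl)ethenyl]-7-methoxychroman
Conditions: n-Bu4NF (2.4 equiv), AcOH (2.4 equiv), THF, 0 °C
Reagents that add atoms: none
Why: Fluoride desilylation should free both phenols, the acetic acid buffer keeping the acid-labile 2-arylchroman ether and the doubly activated C4–H away from strong acid or base.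

**Compound list**

1 | 2-bromo-3-hydroxy-4-methoxybenzaldehyde | COc1ccc(C=O)c(Br)c1O | starting material
2 | 2-bromo-3-formyl-6-methoxyphenyl trifluoromethanesulfonate | COc1ccc(C=O)c(Br)c1OS(=O)(=O)C(F)(F)F | intermediate
3 | rac-2-bromo-3-(1-hydroxyprop-2-en-1-yl)-6-methoxyphenyl trifluoromethanesulfonate | COc1ccc(C(O)C=C)c(Br)c1OS(=O)(=O)C(F)(F)F | intermediate
4 | methyl 3-(4-hydroxyphenyl)propanoate | COC(=O)CCc1ccc(O)cc1 | starting material
5 | methyl 3-[4-(tert-butyldimethylsilyloxy)phenyl]propanoate | COC(=O)CCc1ccc(O[Si](C)(C)C(C)(C)C)cc1 | intermediate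
6 | 3-[4-(tert-butyldimethylsilyloxy)phenyl]propanal | O=CCCc1ccc(O[Si](C)(C)C(C)(C)C)cc1 | intermediate
7 | (2R,3R)-3-[2-bromo-4-methoxy-3-(TfO)phenyl]-2-[4-(TBSO)benzyl]pent-4-enal | O=C[C@H](Cc1ccc(O[Si](C)(C)C(C)(C)C)cc1)[C@@H](C=C)c1ccc(OC)c(OS(=O)(=O)C(F)(F)F)c1Br | intermediate
8 | 2,4-dimethoxyphenylmagnesium bromide | COc1ccc([Mg]Br)c(OC)c1 | starting material
9 | (2R,3R)-3-[2-bromo-4-methoxy-3-(TfO)phenyl]-2-[4-(TBSO)benzyl]-1-(2,4-dimethoxyphenyl)pent-4-en-1-ol, both C1 epimers | COc1ccc(C(O)[C@H](Cc2ccc(O[Si](C)(C)C(C)(C)C)cc2)[C@@H](C=C)c2ccc(OC)c(OS(=O)(=O)C(F)(F)F)c2Br)c(OC)c1 | intermediate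
10 | (2R,3R)-3-[2-bromo-4-methoxy-3-(TfO)phenyl]-2-[4-(TBSO)benzyl]-1-(2,4-dimethoxyphenyl)pent-4-en-1-one | COc1ccc(C(=O)[C@H](Cc2ccc(O[Si](C)(C)C(C)(C)C)cc2)[C@@H](C=C)c2ccc(OC)c(OS(=O)(=O)C(F)(F)F)c2Br)c(OC)c1 | intermediate
11 | (1R,2R,3R)-3-[2-bromo-4-methoxy-3-(TfO)phenyl]-2-[4-(TBSO)benzyl]-1-(2,4-dimethoxyphenyl)pent-4-en-1-ol | O[C@@H](c1ccc(OC)cc1OC)[C@H](Cc1ccc(O[Si](C)(C)C(C)(C)C)cc1)[C@@H](C=C)c1ccc(OC)c(OS(=O)(=O)C(F)(F)F)c1Br | intermediate
12 | lithium alkoxide of 11 with ring A as the C8–C8a aryne (bromide and triflate lost) | [Li]O[C@@H](c1ccc(OC)cc1OC)[C@H](Cc1ccc(O[Si](C)(C)C(C)(C)C)cc1)[C@@H](C=C)C1=CC=C(OC)C#C1 | intermediate (not isolated)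
13 | (2R,3R,4R)-3-[4-(TBSO)benzyl]-2-(2,4-dimethoxyphenyl)-4-ethenyl-8-lithio-7-methoxychroman | COc1ccc2c(c1[Li])O[C@@H](c1ccc(OC)cc1OC)[C@H](Cc1ccc(O[Si](C)(C)C(C)(C)C)cc1)[C@H]2C=C | intermediate (not isolated)
14 | (2R,3R,4R)-3-[4-(TBSO)benzyl]-2-(2,4-dimethoxyphenyl)-4-ethenyl-7-methoxychroman | COc1ccc2c(c1)O[C@@H](c1ccc(OC)cc1OC)[C@H](Cc1ccc(O[Si](C)(C)C(C)(C)C)cc1)[C@H]2C=C | intermediate
15 | 4-(tert-butyldimethylsilyloxy)styrene | C=Cc1ccc(O[Si](C)(C)C(C)(C)C)cc1 | starting material
16 | (2R,3R,4R)-3-[4-(TBSO)benzyl]-2-(2,4-dimethoxyphenyl)-7-methoxy-4-[(E)-2-(4-(TBSO)phenyl)ethenyl]chroman | COc1ccc2c(c1)O[C@@H](c1ccc(OC)cc1OC)[C@H](Cc1ccc(O[Si](C)(C)C(C)(C)C)cc1)[C@H]2/C=C/c1ccc(O[Si](C)(C)C(C)(C)C)cc1 | intermediate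
17 | caraganin C | COc1ccc2c(c1)O[C@@H](c1ccc(OC)cc1OC)[C@H](Cc1ccc(O)cc1)[C@H]2/C=C/c1ccc(O)cc1 | target

**Step count and risks**

Total step count: 11. Longest linear sequence: 9 steps (steps 1, 2, 5, 6, 7, 8, 9, 10, 11).

Steps most likely to fail:

Step 9 (key step). What may go wrong: attack of n-BuLi on the triflate sulfur or an anionic thia-Fries shift in place of elimination, and capture of the aryne between molecules. Fallback (cross-coupling in place of the aryne): starting from 11, a copper-catalysed Ullmann-type intramolecular etherification at the C8a bromide (CuI, 3,4,7,8-tetramethyl-1,10-phenanthroline, Cs2CO3, toluene, 100 °C) should leave the triflate untouched and give (2R,3R,4R)-3-[4-(TBSO)benzyl]-2-(2,4-dimethoxyphenyl)-4-ethenyl-7-methoxychroman-8-yl trifluoromethanesulfonate F1. Reductive removal of the C8 triflate (Pd(OAc)2, 1,1'-bis(diphenylphosphino)ferrocene, HCO2H, Et3N, DMF, 60 °C) then rejoins the route at 14.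

Step 5. What may go wrong: loss of branched selectivity and of catalyst control because the ortho bromide crowds the allyl terminus, and epimerisation of the aldehyde α-centre. Fallback (auxiliary control in place of dual catalysis): starting from 2, a Horner–Wadsworth–Emmons reaction with diethyl {2-oxo-2-[(4R)-2-oxo-4-phenyl-1,3-oxazolidin-3-yl]ethyl}phosphonate (LiCl, i-Pr2NEt, MeCN) should give (4R)-3-{(E)-3-[2-bromo-4-methoxy-3-(TfO)phenyl]prop-2-enoyl}-4-phenyl-1,3-oxazolidin-2-one F2. Copper-mediated conjugate addition of CH2=CHMgBr (CuBr·SMe2, THF, −40 °C) anti to the phenyl group of the chelated acyl oxazolidinone should give (4R)-3-{(3S)-3-[2-bromo-4-methoxy-3-(TfO)phenyl]pent-4-enoyl}-4-phenyl-1,3-oxazolidin-2-one F3. Alkylation of its sodium enolate (NaN(SiMe3)2, THF, −78 °C) with 4-(tert-butyldimethylsilyloxy)benzyl bromide, again anti to the phenyl group, should give (4R)-3-{(2R,3R)-3-[2-bromo-4-methoxy-3-(TfO)phenyl]-2-[4-(TBSO)benzyl]pent-4-enoyl}-4-phenyl-1,3-oxazolidin-2-one F4. LiBH4 (THF, H2O, 0 °C) cleaves the auxiliary to (2R,3R)-3-[2-bromo-4-methoxy-3-(TfO)phenyl]-2-[4-(TBSO)benzyl]pent-4-en-1-ol F5, and Dess–Martin oxidation of F5 returns to the route at 7.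

Step 8. What may go wrong: poor facial selectivity in hydride delivery if the α-centre discriminates too little between the benzyl group and the branched arm. Fallback (C2 set by catalyst-controlled C–C bond formation in place of reduction): starting from 7, the mixed arylzinc reagent made from 2,4-dimethoxyphenylboronic acid and Et2Zn is added with a chiral β-amino alcohol ligand (3-exo-morpholinoisoborneol, the enantiomer that delivers the aryl group to give the 1R carbinol). A substrate bias too weak to control step 8 should be overridden by the ligand. This gives 11 directly and bypasses 9 and 10.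

**Further compounds**

F1 | step 9 | (2R,3R,4R)-3-[4-(TBSO)benzyl]-2-(2,4-dimethoxyphenyl)-4-ethenyl-7-methoxychroman-8-yl trifluoromethanesulfonate | COc1ccc2c(c1OS(=O)(=O)C(F)(F)F)O[C@@H](c1ccc(OC)cc1OC)[C@H](Cc1ccc(O[Si](C)(C)C(C)(C)C)cc1)[C@H]2C=C
F2 | step 5 | (4R)-3-{(E)-3-[2-bromo-4-methoxy-3-(TfO)phenyl]prop-2-enoyl}-4-phenyl-1,3-oxazolidin-2-one | COc1ccc(/C=C/C(=O)N2C(=O)OC[C@H]2c2ccccc2)c(Br)c1OS(=O)(=O)C(F)(F)F
F3 | step 5 | (4R)-3-{(3S)-3-[2-bromo-4-methoxy-3-(TfO)phenyl]pent-4-enoyl}-4-phenyl-1,3-oxazolidin-2-one | C=C[C@H](CC(=O)N1C(=O)OC[C@H]1c1ccccc1)c1ccc(OC)c(OS(=O)(=O)C(F)(F)F)c1Br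
F4 | step 5 | (4R)-3-{(2R,3R)-3-[2-bromo-4-methoxy-3-(TfO)phenyl]-2-[4-(TBSO)benzyl]pent-4-enoyl}-4-phenyl-1,3-oxazolidin-2-one | C=C[C@H]([C@@H](Cc1ccc(O[Si](C)(C)C(C)(C)C)cc1)C(=O)N1C(=O)OC[C@H]1c1ccccc1)c1ccc(OC)c(OS(=O)(=O)C(F)(F)F)c1Br
F5 | step 5 | (2R,3R)-3-[2-bromo-4-methoxy-3-(TfO)phenyl]-2-[4-(TBSO)benzyl]pent-4-en-1-ol | OC[C@H](Cc1ccc(O[Si](C)(C)C(C)(C)C)cc1)[C@@H](C=C)c1ccc(OC)c(OS(=O)(=O)C(F)(F)F)c1Br
F0 | step 8 | none | none
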